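(The numbers in the tables were computed on assumed constants; the scatter is artificial.)

My colleague, who made the forecast, and I disagree about one flask: how its rate of making product answers to the precatalyst charge once 10% of the starting material has reacted.

| setting | epsilon | gamma | alpha | flask |
|---|---|---|---|---|
| starting material | 0.038 M | 0.15 M | 0.077 M | 0.077 M |
| precatalyst | 0.22 mM | 0.22 mM | 0.33 mM | 0.22 mM |
| remark | run made earlier | run made earlier | run made earlier |  |

| run | time / h | product / % | starting material / % |
|---|---|---|---|
| epsilon | 1.00 | 0 | 101 |
| epsilon | 2.00 | 1 | 98 |
| epsilon | 5.00 | 1 | 94 |
| epsilon | 12.0 | 6 | 85 |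
| gamma | 3.00 | 3 | 98 |
| gamma | 6.00 | 0 | 95 |
| gamma | 10.0 | 9 | 90 |
| gamma | 12.0 | 9 | 87 |
| alpha | 1.00 | 1 | 95 |
| alpha | 2.00 | 1 | 97 |
| alpha | 5.00 | 1 | 94 |
| alpha | 12.0 | 15 | 80 |

(scatter of a reading: 1.5 percentage points)

- what has gone from starting material into another species counts as reacted, even if it can come back

- factor on the rate of making product when 10% of the starting material are converted if precatalyst is charged twice over
- factor on the rate when 10% of the starting material are converted if precatalyst is charged at 1.2 mM instead

We agree that the kinetics look first order in starting material, since the fractional loss read at 12.0 h is 15.0% from 0.038 M and 13.0% from 0.15 M. She holds that precatalyst merely stretches the clock: “the rate at fixed conversion is first order in catalyst”. Her best evidence is the alpha run, which has 1.50 times the precatalyst and at 12.0 h shows 2.00 times the mean product of the epsilon and gamma runs, close to the 2.25 that the square of that factor gives. Her forecast is 2 (range 1.4 to 2.5) for doubling and 5 (range 2.4 to 7.5) at 1.2 mM.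

I read the lag as an induction period. Working catalyst, on this view, appears from precatalyst at a pace of its own, so early on it grows as charge times time, and product as charge times time squared. That predicts 1.50 for the alpha comparison, so the reading of 2.00 lies nearer her figure than mine, though with 1.5 percentage points on readings this small it does not exclude mine.

Equal conversion, on this view, needs equal charge times time squared. The rate, charge times time, therefore goes as the charge to the power 0.500. I call this exponent the ramp order, the power of the precatalyst charge in the rate at fixed conversion. Hers is 1. Mine gives 1.41 and 2.34, which are not her numbers.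

The simulation gives 1.60 and 2.99.

    starting material + free catalyst ⇌ catalyst intermediate (K = 19.0 M⁻¹, k = 2.10 M⁻¹ min⁻¹)
    catalyst intermediate → free catalyst + product (k = 5.60 min⁻¹)
    starting material ⇌ dormant form (K = 0.940, k = 7.50 × 10⁻⁵ min⁻¹)
    precatalyst → free catalyst (k = 0.00110 min⁻¹)

As ramp orders these are 0.678 for doubling and 0.646 for the flask at 1.2 mM, each nearer my 0.500 than her 1. In this flask the half-life of precatalyst, 10.5 h, is longer than the 9.44 h taken to reach 10% conversion. At that conversion free catalyst, the resting state, is 45.2% of the catalyst in this flask and catalyst intermediate 1.15%; the region of her proportion, with the catalyst out of the precatalyst, is reached in this flask by 200 h, when precatalyst stands at 0% and free catalyst at 99.9%.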